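The numbers in the tables were computed on assumed constants; scatter was added.

The south-west vessel is closed, stirred and held at the temperature of the two earlier flasks, with substrate and reagent as charged below.

common to all: reagent 240 mM

| run | substrate | time |
|---|---|---|
| north-west | 120 mM |  |
| north | 360 mM |  |
| south-west | 120 mM | 190 s |

| run | time / s | [substrate] / mM |
|---|---|---|
| north-west run | 9.4 | 100.6 |
| north-west run | 19 | 86.1 |
| north-west run | 28 | 74.3 |
| north-west run | 38 | 62.8 |
| north-west run | 47 | 54.9 |
| north-west run | 56 | 48.5 |
| north-west run | 66 | 42.4 |
| north-west run | 75 | 37.8 |
| north run | 9.4 | 285.5 |
| north run | 19 | 233.8 |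
| north run | 28 | 197.8 |
| north run | 38 | 168.7 |
| north run | 47 | 149.1 |
| north run | 56 | 133.9 |
| north run | 66 | 118.8 |
| north run | 75 | 106.6 |

(standard deviation of a reading: 0.6 mM)

1. order of the initial rate in [substrate], near the charge of the north-west run, the rate being that where two percent of its substrate are target (one fixed amount of target, the same in the runs compared)
2. substrate in the south-west run at 190 s, as a share of the substrate charged

- Overall: substrate + reagent -> target.
- Constant volume, constant temperature.
- "The second partner" is reagent.
- An order is taken over about fifteen percent of the charge, up and down.

The north flask had lost 253 mM of substrate by 75 s, so its count stood at 1.06: this is the reagent turnover count, substrate lost per reagent charged. The overall equation takes one reagent per substrate, so the north reading, above the reagent charge, puts about 13.4 mM or more of that substrate, as read, on a road using no reagent.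

In the south-west flask, substrate is the limiting reagent, and the count cannot pass 0.500. The north-west flask reached 0.342 at 75 s. The south-west flask has the north-west charge, so my own reckoning carries the north-west fall, read as 0.0131 s⁻¹ between 56 s and 75 s, forward unchanged; that leaves c(substrate) near 8.36 mM at 190 s in the south-west flask, a count of 0.465. Leave the south-west vessel shut and add no substrate, so that its charge stays that of the north-west flask.

The forecast, holding that “substrate has a second sink that uses no reagent”, gives 9.2% left in the south-west flask, more than the 6.97% of my reckoning, a count of 0.454, and an order of 1.2.

The south-west flask gives 8.41% of its substrate left at 190 s, and the order near the north-west charge is 1.0; the rate of product formation in the north flask over that in the north-west flask, both where the same amount of target has been made, is 3.0 for a charge ratio of 3.00.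

    substrate + reagent → target (0.01400 L mol⁻¹ s⁻¹)
    substrate + 2 reagent → target + reagent (0.2090 L² mol⁻² s⁻¹)
    substrate + reagent + target → 2 target (0.2720 L² mol⁻² s⁻¹)
    2 substrate → homo dimer (0.01680 L mol⁻¹ s⁻¹)

The south-west count at 190 s is 0.458. In the north flask, the target made reaches 180 mM at 140 s, which is 0.750 of its reagent charge.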